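## Retrosynthetic overview

- **Feature.** In the chroman core (O1, C2, C3, C4; ring A = C4a–C8a), C2 carries both the aryl ether oxygen O1 and the oxygenated ring Ar'. It is therefore a latent O-aryl oxocarbenium carbon. C4 is bonded to C4a, a ring A carbon ortho to O1, ortho to the C5 oxygen and para to the C7 oxygen.
- **Key disconnection.** C2–C3 and C4–C4a are cut together (cationic 2-oxadiene [4+2], oxa-Povarov). O1–C2 is built first as a mixed acetal. C3–C4 come from the Z double bond of (Z)-2,6-dimethylhepta-2,4-diene, and its second double bond ends up as a 2-methylpropenyl group, a masked isobutyl.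
- **Leaving group.** The acetal carbon carries pivalate rather than methoxide. Aryl methyl acetals tend to ionise by loss of the phenol, whereas an aryl acyloxy acetal can only lose the carboxylate.
- **Spectator groups.** Bromine at C6, C3' and C5' closes the free nucleophilic ring positions during the annulation. Each bromine is later exchanged for a formyl group, and the five methyl ethers are cleaved last.
- **Ring order.** Both benzene rings are purchased. The pyran ring (O1–C2–C3–C4–C4a–C8a) is the only ring formed (step 7).

Key step: step 7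

Assumption: the (S,S) antipode of the chiral acid is taken to deliver (2R); if the sense of induction is the opposite, the (R,R) acid is used with no other change.

## Route

Step 1
Reactants: 1 2-bromo-1,3-dimethoxybenzene
Product: 2 2-(4-bromo-3,5-dimethoxyphenyl)-4,4,5,5-tetramethyl-1,3,2-dioxaborolane
Conditions: B2pin2 (1.0 equiv), [Ir(OMe)(cod)]2 (1.5 mol %), 4,4'-di-tert-butyl-2,2'-bipyridine (3 mol %), THF, 80 °C
Reagents that add atoms: bis(pinacolato)diboron, CC1(C)OB(OC1(C)C)B1OC(C)(C)C(C)(C)O1
Why: Iridium-catalysed aromatic C–H borylation is governed by sterics, and C5–H of 1 is the only ring C–H without an ortho substituent, so boron should enter para to bromine while the C–Br bond is left alone.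

Step 2
Reactants: 2 2-(4-bromo-3,5-dimethoxyphenyl)-4,4,5,5-tetramethyl-1,3,2-dioxaborolane
Product: 3 4-bromo-3,5-dimethoxyphenol
Conditions: 30% aq H2O2, NaOH, THF, 0 °C; then 1 M HCl
Reagents that add atoms: hydrogen peroxide, OO
Why: Boronate oxidation, in which hydroperoxide adds to boron and the aryl group migrates from boron to oxygen at the same ring position, gives the phenol isomer that direct bromination of 3,5-dimethoxyphenol would not give cleanly.

Step 3
Reactants: 4 2,4,6-trimethoxybenzaldehyde
Product: 5 3,5-dibromo-2,4,6-trimethoxybenzaldehyde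
Conditions: NBS (2.2 equiv), MeCN, 0 °C → rt
Reagents that add atoms: N-bromosuccinimide, O=C1CCC(=O)N1Br
Why: Electrophilic aromatic bromination, since C3 and C5 are the only free positions of 4 and each lies ortho/para to all three methoxy groups, so two equivalents of NBS should fill both.

Step 4
Reactants: 5 3,5-dibromo-2,4,6-trimethoxybenzaldehyde
Product: 6 chloro(3,5-dibromo-2,4,6-trimethoxyphenyl)methyl 2,2-dimethylpropanoate (racemic)
Conditions: PivCl (1.5 equiv), ZnCl2 (5 mol %), CH2Cl2, 0 °C → rt; evaporated and used crude
Reagents that add atoms: pivaloyl chloride, CC(C)(C)C(=O)Cl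
Why: ZnCl2-catalysed addition of an acyl chloride across an aldehyde carbonyl group (α-chloroalkyl ester synthesis), in which the two bromines and the twisted methoxy groups temper the donor power of the ring enough for the covalent chloride to persist.

Step 5
Reactants: 6 chloro(3,5-dibromo-2,4,6-trimethoxyphenyl)methyl 2,2-dimethylpropanoate; 3 4-bromo-3,5-dimethoxyphenol
Product: 7 (4-bromo-3,5-dimethoxyphenoxy)(3,5-dibromo-2,4,6-trimethoxyphenyl)methyl 2,2-dimethylpropanoate (aryl acyloxy acetal, racemic)
Conditions: Cs2CO3 (1.2 equiv), MeCN, 0 °C; filtration through Et3N-deactivated silica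
Reagents that add atoms: none
Why: Williamson-type O-alkylation, in which the deprotonated phenol oxygen of 3 displaces the very reactive α-acyloxybenzylic chloride, the polar aprotic medium favours O- over C-alkylation, and the tert-butyl group keeps the nucleophile off the acyl carbon; the new acetal centre is racemic and is erased in step 7.

Step 6
Reactants: 8 isobutyltriphenylphosphonium bromide; 9 3-methylbut-2-enal
Product: 11 (Z)-2,6-dimethylhepta-2,4-diene, via isobutylidenetriphenylphosphorane 10 (not isolated)
Conditions: NaN(SiMe3)2, THF, 0 °C; then 9, −78 °C → rt; pentane trituration, distillation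
Reagents that add atoms: none
Why: Wittig olefination, in which a non-stabilised ylide under lithium-salt-free conditions adds to the aldehyde under kinetic control and should give the Z alkene, with the trisubstituted double bond of 9 carried through unchanged.

Step 7
Reactants: 7 (4-bromo-3,5-dimethoxyphenoxy)(3,5-dibromo-2,4,6-trimethoxyphenyl)methyl 2,2-dimethylpropanoate; 11 (Z)-2,6-dimethylhepta-2,4-diene
Product: 14 (2R,3R,4S)-6-bromo-2-(3,5-dibromo-2,4,6-trimethoxyphenyl)-5,7-dimethoxy-4-(2-methylprop-1-enyl)-3-(propan-2-yl)chroman (2,3-trans, 3,4-cis), via aryl oxocarbenium ion 12 (not isolated), via allyl cation 13 (not isolated)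
Conditions: (S,S)-HN[P(=NSO2CF3)(O2C20H10Ar2)]2, Ar = 3,5-(CF3)2C6H3 (imidodiphosphorimidate acid from two (S)-3,3'-Ar2-BINOL units, 10 mol %), 11 (3 equiv), 4 Å MS, toluene/CH2Cl2 4:1, −60 °C, slow addition of 7
Reagents that add atoms: none
Why: Proposed new method: the chiral acid protonates the pivalate carbonyl and pivalic acid leaves, the only productive ionisation because carboxylate is the better leaving group and the alternative acyloxy cation is far less stabilised, so the (E)-aryl oxocarbenium ion 12 forms as a contact ion pair with the confined chiral anion. C2 of 12 is attacked by the isopropyl-bearing diene terminus, the one position whose attack leaves an allyl cation with a tertiary end (13), and C4a, one of two equivalent ring A carbons ortho to O1, then captures the secondary allyl terminus in a 6-exo-trig Friedel–Crafts closure of the pyran ring, after which loss of the ring proton restores aromaticity and regenerates the acid (overall a cationic inverse-demand [4+2] annulation). The closest known reaction types are the racemic SnCl4-promoted oxa-Povarov annulation of aryl oxocarbenium ions with alkenes and dienes, and counteranion-directed asymmetric additions to oxocarbenium ions generated from lactol acetates; the enantioselective annulation itself has no precedent. C2 is set by the chiral anion, which covers one face of 12; C3 is set relative to C2 by an exo approach (both alkene substituents turned away from ring A) that leads to the 2,3-trans diequatorial half-chair. C4 follows from the Z geometry of the reacting double bond if closure outruns C3–C4 rotation in 13, and otherwise from peri strain with the 5-methoxy group, which pushes the 2-methylpropenyl group pseudoaxial, so both regimes should converge on 3,4-cis. The step needs ionisation towards 12, attack at the hindered diene terminus and ring closure ahead of intermolecular arylation; these are secured by the acyloxy leaving group, the tertiary-ended allyl cation, the bromine blocking of C6, C3' and C5', and excess diene with slow addition of 7 at low temperature.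

Step 8
Reactants: 14 (2R,3R,4S)-6-bromo-2-(3,5-dibromo-2,4,6-trimethoxyphenyl)-5,7-dimethoxy-4-(2-methylprop-1-enyl)-3-(propan-2-yl)chroman
Product: 15 (2R,3R,4S)-6-bromo-2-(3,5-dibromo-2,4,6-trimethoxyphenyl)-5,7-dimethoxy-4-(2-methylpropyl)-3-(propan-2-yl)chroman
Conditions: H2 (50 bar), [Ir(cod)(PCy3)(py)]PF6 (5 mol %), CH2Cl2, rt
Reagents that add atoms: none
Why: Homogeneous hydrogenation with the cationic iridium catalyst saturates hindered trisubstituted alkenes yet neither inserts into aryl C–Br bonds nor hydrogenolyses the benzylic C2–O1 bond, both of which Pd/C would threaten; no stereocentre is made or touched.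

Step 9
Reactants: 15 (2R,3R,4S)-6-bromo-2-(3,5-dibromo-2,4,6-trimethoxyphenyl)-5,7-dimethoxy-4-(2-methylpropyl)-3-(propan-2-yl)chroman
Product: 17 5-[(2R,3R,4S)-6-formyl-5,7-dimethoxy-4-(2-methylpropyl)-3-(propan-2-yl)chroman-2-yl]-2,4,6-trimethoxybenzene-1,3-dicarbaldehyde, via trilithiated chroman 16 (not isolated)
Conditions: t-BuLi (6.2 equiv), THF, −78 °C, 30 min; DMF (12 equiv), −78 → 0 °C; 1 M HCl
Reagents that add atoms: N,N-dimethylformamide, CN(C)C=O; tert-butyllithium, [Li]C(C)(C)C (lithium of 16 only)
Why: Threefold bromine–lithium exchange followed by formylation with DMF (Bouveault aldehyde synthesis), where exchange at −78 °C is much faster than deprotonation and each C–Li bond of 16 is flanked by two methoxy groups that stabilise it by chelation and induction, which makes the polylithiated species accessible.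

Step 10
Reactants: 17 5-[(2R,3R,4S)-6-formyl-5,7-dimethoxy-4-(2-methylpropyl)-3-(propan-2-yl)chroman-2-yl]-2,4,6-trimethoxybenzene-1,3-dicarbaldehyde
Product: 18 5-[(2R,3R,4S)-6-formyl-5,7-dihydroxy-4-(2-methylpropyl)-3-(propan-2-yl)chroman-2-yl]-2,4,6-trihydroxybenzene-1,3-dicarbaldehyde (CNP0328914.1)
Conditions: BCl3 (15 equiv), n-Bu4NI (6 equiv), CH2Cl2, −78 → 0 °C; ice-water
Reagents that add atoms: none
Why: Lewis-acid ether cleavage, in which each of the five methoxy groups is ortho to a formyl group so that boron binds in a six-membered chelate or beside a boron-complexed carbonyl and iodide removes the methyl group by SN2, while C2–O1 should survive because the boron-complexed diformyl ring Ar' cannot support a cation at C2 and C2 is too hindered for SN2; the three stereocentres are not involved.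

## Compound list

1 | 2-bromo-1,3-dimethoxybenzene | COc1cccc(OC)c1Br | starting material
2 | 2-(4-bromo-3,5-dimethoxyphenyl)-4,4,5,5-tetramethyl-1,3,2-dioxaborolane | COc1cc(B2OC(C)(C)C(C)(C)O2)cc(OC)c1Br | intermediate
3 | 4-bromo-3,5-dimethoxyphenol | COc1cc(O)cc(OC)c1Br | intermediate
4 | 2,4,6-trimethoxybenzaldehyde | COc1cc(OC)c(C=O)c(OC)c1 | starting material
5 | 3,5-dibromo-2,4,6-trimethoxybenzaldehyde | COc1c(Br)c(OC)c(C=O)c(OC)c1Br | intermediate
6 | chloro(3,5-dibromo-2,4,6-trimethoxyphenyl)methyl 2,2-dimethylpropanoate (racemic) | CC(C)(C)C(=O)OC(Cl)c1c(OC)c(Br)c(OC)c(Br)c1OC | intermediate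
7 | (4-bromo-3,5-dimethoxyphenoxy)(3,5-dibromo-2,4,6-trimethoxyphenyl)methyl 2,2-dimethylpropanoate (racemic) | CC(C)(C)C(=O)OC(Oc1cc(OC)c(Br)c(OC)c1)c1c(OC)c(Br)c(OC)c(Br)c1OC | intermediate
8 | isobutyltriphenylphosphonium bromide | CC(C)C[P+](c1ccccc1)(c1ccccc1)c1ccccc1.[Br-] | starting material
9 | 3-methylbut-2-enal | CC(C)=CC=O | starting material
10 | isobutylidenetriphenylphosphorane (not isolated) | CC(C)C=P(c1ccccc1)(c1ccccc1)c1ccccc1 | intermediate
11 | (Z)-2,6-dimethylhepta-2,4-diene | CC(C)/C=C\C=C(C)C | intermediate
12 | (E)-aryl oxocarbenium ion, ion pair with the chiral anion (not isolated) | COc1cc(/[O+]=C/c2c(OC)c(Br)c(OC)c(Br)c2OC)cc(OC)c1Br | intermediate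
13 | allyl cation with C2 and C3 configured as in 14, drawn in its tertiary form (not isolated) | COc1cc(O[C@@H](c2c(OC)c(Br)c(OC)c(Br)c2OC)[C@@H](/C=C/[C+](C)C)C(C)C)cc(OC)c1Br | intermediate
14 | (2R,3R,4S)-6-bromo-2-(3,5-dibromo-2,4,6-trimethoxyphenyl)-5,7-dimethoxy-4-(2-methylprop-1-enyl)-3-(propan-2-yl)chroman | CC(C)=C[C@@H]1c2c(cc(OC)c(Br)c2OC)O[C@@H](c2c(OC)c(Br)c(OC)c(Br)c2OC)[C@@H]1C(C)C | intermediate
15 | (2R,3R,4S)-6-bromo-2-(3,5-dibromo-2,4,6-trimethoxyphenyl)-5,7-dimethoxy-4-(2-methylpropyl)-3-(propan-2-yl)chroman | CC(C)C[C@@H]1c2c(cc(OC)c(Br)c2OC)O[C@@H](c2c(OC)c(Br)c(OC)c(Br)c2OC)[C@@H]1C(C)C | intermediate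
16 | 6,3',5'-trilithiated chroman (not isolated) | CC(C)C[C@@H]1c2c(cc(OC)c([Li])c2OC)O[C@@H](c2c(OC)c([Li])c(OC)c([Li])c2OC)[C@@H]1C(C)C | intermediate
17 | 5-[(2R,3R,4S)-6-formyl-5,7-dimethoxy-4-(2-methylpropyl)-3-(propan-2-yl)chroman-2-yl]-2,4,6-trimethoxybenzene-1,3-dicarbaldehyde | CC(C)C[C@@H]1c2c(cc(OC)c(C=O)c2OC)O[C@@H](c2c(OC)c(C=O)c(OC)c(C=O)c2OC)[C@@H]1C(C)C | intermediate
18 | 5-[(2R,3R,4S)-6-formyl-5,7-dihydroxy-4-(2-methylpropyl)-3-(propan-2-yl)chroman-2-yl]-2,4,6-trihydroxybenzene-1,3-dicarbaldehyde | CC(C)C[C@@H]1c2c(cc(O)c(C=O)c2O)O[C@@H](c2c(O)c(C=O)c(O)c(C=O)c2O)[C@@H]1C(C)C | target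

## Step count

Total step count: 10.

Longest linear sequence: 7 steps (3, 4, 5, 7, 8, 9, 10). The branch 1, 2, 5, 7, 8, 9, 10 is equally long.

## Steps most likely to fail

**Step 7.**
- What may go wrong:
  - poor facial discrimination by the anion on a very bulky cation;
  - loss of the Z to 3,4-cis transfer through bond rotation in 13;
  - acid-induced isomerisation or oligomerisation of the diene;
  - capture of the cations by pivalic acid or by ring A of a second molecule of 7;
  - sluggish C2–C3 bond formation between two hindered carbons.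
- Fallback: the polarity is reversed to the known ortho-quinone methide hetero-Diels–Alder route, followed by resolution. It sets out from 5 and 3 and comes back to the route at 15, so steps 4 to 8 are bypassed. Julia–Kocienski olefination of 5 with 5-[(2-methylpropyl)sulfonyl]-1-phenyl-1H-tetrazole (KN(SiMe3)2, THF, −78 °C) should give (E)-1,3-dibromo-2,4,6-trimethoxy-5-(3-methylbut-1-enyl)benzene F1. Ortho-specific condensation of 3 with 3-methylbutanal and PhB(OH)2 (cat. propionic acid, toluene, Dean–Stark) should give 6-bromo-5,7-dimethoxy-4-(2-methylpropyl)-2-phenyl-4H-1,3,2-benzodioxaborinine F2. Heating F2 with F1 (toluene, sealed tube, 160–180 °C) releases (6Z)-4-bromo-3,5-dimethoxy-6-(3-methylbutylidene)cyclohexa-2,4-dien-1-one F3, in which the isobutyl chain turns away from the neighbouring methoxy group. The [4+2] addition of F3 to F1 joins O1 to the benzylic carbon and C4 to the isopropyl-bearing carbon. The E alkene fixes 2,3-trans, and an aryl-endo approach should give 3,4-cis, leading to the racemic tribromochroman F4. Preparative chromatography on a chiral stationary phase then delivers 15.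

**Step 9.**
- What may go wrong:
  - incomplete exchange on ring Ar' once the first lithium is in place;
  - partial protonation of the aryllithium sites;
  - competing deprotonation at C8–H between O1 and the 7-methoxy group by excess base.
- Fallback: the formyl carbons are brought in by cross-coupling instead of through a polyanion. It sets out from 15 and comes back at 17. Threefold Suzuki–Miyaura vinylation of 15 with potassium vinyltrifluoroborate (Pd(OAc)2, SPhos, K2CO3, toluene/H2O, 90 °C) should give (2R,3R,4S)-6-ethenyl-2-(3,5-diethenyl-2,4,6-trimethoxyphenyl)-5,7-dimethoxy-4-(2-methylpropyl)-3-(propan-2-yl)chroman F5. Lemieux–Johnson cleavage of the three vinyl groups (OsO4 cat., NaIO4, 2,6-lutidine, dioxane/H2O) gives 17.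

**Step 10.**
- What may go wrong:
  - stalling after the chelation-assisted cleavages, since one ether of ring A and the 4'-ether share formyl groups that are already chelated;
  - Lewis-acid-induced opening of the pyran at C2–O1, followed by reclosure through the C5 oxygen or with loss of the C2 configuration.
- Fallback: electrophilic activation of oxygen is abandoned in favour of nucleophilic attack on the methyl carbons. It sets out from 17 and comes back at 18. Lithium 4-methylbenzenethiolate (excess, DMPU/toluene, 110 °C) uses the ortho/para formyl groups to make each aryloxide a leaving group under non-acidic conditions, and acidification then gives 18 directly. No new isolable compound arises (F0).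

## Further compounds

F1 | step 7 | (E)-1,3-dibromo-2,4,6-trimethoxy-5-(3-methylbut-1-enyl)benzene | COc1c(Br)c(OC)c(/C=C/C(C)C)c(OC)c1Br
F2 | step 7 | 6-bromo-5,7-dimethoxy-4-(2-methylpropyl)-2-phenyl-4H-1,3,2-benzodioxaborinine (racemic) | CC(C)CC1OB(c2ccccc2)Oc2cc(OC)c(Br)c(OC)c21
F3 | step 7 | (6Z)-4-bromo-3,5-dimethoxy-6-(3-methylbutylidene)cyclohexa-2,4-dien-1-one | CC(C)C/C=C1\C(=O)C=C(OC)C(Br)=C1OC
F4 | step 7 | racemic 2,3-trans-3,4-cis tribromochroman (15 and its enantiomer) | CC(C)C[C@@H]1c2c(cc(OC)c(Br)c2OC)O[C@@H](c2c(OC)c(Br)c(OC)c(Br)c2OC)[C@@H]1C(C)C.CC(C)C[C@H]1c2c(cc(OC)c(Br)c2OC)O[C@H](c2c(OC)c(Br)c(OC)c(Br)c2OC)[C@H]1C(C)C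
F5 | step 9 | (2R,3R,4S)-6-ethenyl-2-(3,5-diethenyl-2,4,6-trimethoxyphenyl)-5,7-dimethoxy-4-(2-methylpropyl)-3-(propan-2-yl)chroman | CC(C)C[C@@H]1c2c(cc(OC)c(C=C)c2OC)O[C@@H](c2c(OC)c(C=C)c(OC)c(C=C)c2OC)[C@@H]1C(C)C
F0 | step 10 | none | none
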